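(Readings and results were generated by integration for substances that don't exist.)

The other capture product, I take it, costs one second nucleophile each and the target one first nucleophile each, so the readings of the alder flask are also a balance of the two nucleophiles. The flask asked about is that same alder flask, followed further.

- alder: starting material 20 mM; first nucleophile 2.5 equiv; second nucleophile 1.8 equiv; protic impurity 1 mM; the very flask that is asked about, followed so far
- flask: starting material 20 mM; first nucleophile 2.50 equiv; second nucleophile 1.80 equiv; protic impurity 1.00 mM; time 3.0 h

alder run (percent of the starting material charged)

| time / min | other capture product / % | target / % |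
|---|---|---|
| 8.00 | 38.6 | 8.3 |
| 25.0 | 66.9 | 14.4 |
| 40.0 | 74.0 | 13.7 |
| 60.0 | 74.8 | 14.4 |
| 90.0 | 75.6 | 12.3 |

(scatter of a reading: 1 percentage point)

- the earlier runs were read with a standard deviation of 1 percentage point

* ratio of other capture product to target at 30 s
* ratio of other capture product to target at 10 min
* ratio of other capture product to target at 3.0 h
* which of other capture product and target there is more of at 3.0 h

The forecaster reads the ratio of other capture product to target as about 4.6 at both 8.00 min and 25.0 min, and then a late creep, “which suggests slow leakage of target to other product”. The forecast is therefore 4.5 at 30 s, 4.7 at 10 min and 8 at 3.0 h, with other capture product ahead.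

I disagree: I read the early ratio as an average over a falling one. On that count the 8.00 min readings put the loss of second nucleophile at 21.4% of its charge, more than the 3.32% they put on the first. If both nucleophiles capture one short-lived species, the ratio being made at any moment is r = s·D/B, with D and B the equivalents remaining and s a constant. Integrated, s is the logarithm of charge over remainder for the second nucleophile, divided by the same for the first. The 8.00 min reading gives 7.15, with the scatter of that target reading. This s is the selectivity factor, the capture rate constant of the second nucleophile over that of the first.

At the charges, r is 5.15, so I expect that at 30 s, above the forecast. From 40.0 min to 90.0 min both products read flat within scatter, so for 3.0 h I take their pooled ratio, 5.55, below the forecast.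

The flask gives 5.26 at 30 s, 5.21 at 10 min and 5.80 at 3.0 h, with other capture product ahead.

    starting material → intermediate (k = 0.0800 min⁻¹)
    first nucleophile + intermediate → target (k = 56.0 M⁻¹ min⁻¹)
    second nucleophile + intermediate → other capture product (k = 410 M⁻¹ min⁻¹)
    target ⇌ isomer of the product (K = 0.380, k = 0.0240 min⁻¹)
    starting material + protic impurity → quenched substrate (k = 25.0 M⁻¹ min⁻¹)

The forecast's view keeps the middle of the run, where its 4.7 stands within the margin, and the ratio does climb afterwards. Between 0.900 h and 3.00 h, though, other capture product goes from 75.8% to 76.7% and target from 13.3% to 13.2%. Put to use at the charges, s gave 5.15 against 5.26.

In a neighbour flask, charged with 4.50 equiv of second nucleophile and the other charges as before, s gives a ratio of 12.9 at the charges. That neighbour flask shows 13.2 at 30 s.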